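The route rests on cutting ring C between the C4 methylene and the ring A carbon C4a. The precursor is an open-chain epoxy ether: 3,5-bis(benzyloxy)phenol bound through oxygen to the benzylic carbon (future C2) of a terminal epoxide (future C3 and C4), threo, both centres already (R). A gold-catalysed 6-endo Friedel–Crafts epoxide–arene cyclisation then forges C4–C4a, closes the pyran ring and releases the C3 hydroxyl in one operation. It exploits the oxygen on C3 next to the C4 methylene (the epoxide retron) and the symmetric, phloroglucinol-type ring A, whose two equivalent ortho carbons are each ortho/para to three oxygens. Acylation with protected syringic acid and hydrogenolysis finish.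

Key step: step 4

Assumption (remark on the chemistry): the benzyl-protected building blocks 1, 5 and 8, and 3,5-bis(benzyloxy)phenylboronic acid used in one fallback, are taken as purchasable. Benzyl protects every phenol so that a single hydrogenolysis frees all six.

Step 1
Reactants: 1 3,4,5-tris(benzyloxy)benzaldehyde; 2 vinylmagnesium bromide
Product: 3 racemic 1-[3,4,5-tris(benzyloxy)phenyl]prop-2-en-1-ol
Conditions: THF, −78 °C to 0 °C; then sat. aq NH4Cl
Reagents that add atoms: none
Why: Grignard 1,2-addition of a vinyl nucleophile to a non-enolisable aryl aldehyde is routine; the carbinol centre is formed racemic on purpose, since step 2 resolves it.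

Step 2
Reactants: 3 racemic 1-[3,4,5-tris(benzyloxy)phenyl]prop-2-en-1-ol
Product: 4 (S)-[(R)-oxiran-2-yl][3,4,5-tris(benzyloxy)phenyl]methanol, the erythro (anti) epoxy alcohol
Conditions: Ti(OiPr)4 (0.2 equiv), L-(+)-diisopropyl tartrate (0.25 equiv), t-BuOOH (0.45 equiv), 4 Å MS, CH2Cl2, −20 °C, stopped below half conversion
Reagents that add atoms: tert-butyl hydroperoxide, CC(C)(C)OO
Why: Sharpless kinetic resolution (titanium–tartrate epoxidation of a secondary allylic alcohol): with L-(+)-DIPT the (R)-enantiomer should be epoxidised much faster than the (S)-enantiomer, on the alkene face that gives the erythro epoxy alcohol, so the tartrate fixes the carbinol centre by selection and the oxirane centre by face control while the (S)-alcohol stays behind.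

Step 3
Reactants: 4 (S)-[(R)-oxiran-2-yl][3,4,5-tris(benzyloxy)phenyl]methanol; 5 3,5-bis(benzyloxy)phenol
Product: 6 (R)-2-{(R)-[3,5-bis(benzyloxy)phenoxy][3,4,5-tris(benzyloxy)phenyl]methyl}oxirane, the threo epoxy ether
Conditions: PPh3, diisopropyl azodicarboxylate (DIAD), toluene, 0 °C to rt
Reagents that add atoms: none
Why: Mitsunobu etherification: the phenoxide of 5 displaces the alkoxyphosphonium group by SN2 with inversion at the benzylic carbon (erythro alcohol to threo ether), the neutral conditions should leave the oxirane untouched, and the electron-withdrawing oxirane next to the reacting carbon holds back ionisation.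

Step 4
Reactants: 6 (R)-2-{(R)-[3,5-bis(benzyloxy)phenoxy][3,4,5-tris(benzyloxy)phenyl]methyl}oxirane
Product: 7 (2R,3R)-5,7-bis(benzyloxy)-2-[3,4,5-tris(benzyloxy)phenyl]chroman-3-ol (penta-O-benzyl epigallocatechin, 2,3-cis)
Conditions: AuCl3 (5 mol%), AgOTf (15 mol%), ClCH2CH2Cl, 0 °C to rt
Reagents that add atoms: none
Why: Cationic trivalent gold from AuCl3/AgOTf binds the epoxide oxygen, the ring A carbon ortho to the ether oxygen attacks the terminal carbon C4 from the back, the arenium ion loses a proton and the gold alkoxide is protonated to the C3 hydroxyl. The closest known reaction type is the gold-catalysed intramolecular Friedel–Crafts cycloalkylation of aryl glycidyl ethers to chroman-3-ols. Ring C closes in the 6-endo mode of epoxide opening (both epoxide carbons end up in the ring); the 5-exo alternative at C3 is strained across the short O–C tether and disfavoured at a secondary carbon flanked by the aryloxy-bearing C2. No stereocentre is created, since C4 becomes a methylene and C4a is aromatic, and C2 and C3 keep their (R,R) configuration because only the C4–O bond breaks, so the 2,3-cis relationship follows from the threo epoxy ether. The step needs regioselectivity at the epoxide, site selectivity between the arenes and an intact benzylic C2–O bond; these are secured by the unsubstituted C4 terminus, by the equivalence of the two ortho carbons of the symmetric 3,5-bis(benzyloxy)phenoxy ring (each ortho/para to three oxygens and more nucleophilic than ring B) and by a mild, low-loading catalyst at room temperature.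

Step 5
Reactants: 7 (2R,3R)-5,7-bis(benzyloxy)-2-[3,4,5-tris(benzyloxy)phenyl]chroman-3-ol; 8 4-(benzyloxy)-3,5-dimethoxybenzoic acid
Product: 9 (2R,3R)-5,7-bis(benzyloxy)-2-[3,4,5-tris(benzyloxy)phenyl]chroman-3-yl 4-(benzyloxy)-3,5-dimethoxybenzoate
Conditions: DCC, DMAP (cat.), CH2Cl2, rt
Reagents that add atoms: none
Why: Steglich esterification (DCC/DMAP acyl transfer) acylates the secondary C3 hydroxyl at oxygen, so no bond to C2 or C3 is broken and the (2R,3R) configuration should be kept, with the benzyl ethers inert.

Step 6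
Reactants: 9 (2R,3R)-5,7-bis(benzyloxy)-2-[3,4,5-tris(benzyloxy)phenyl]chroman-3-yl 4-(benzyloxy)-3,5-dimethoxybenzoate
Product: 10 epigallocatechin 3-O-(3,5-di-O-methylgallate), (2R,3R)-5,7-dihydroxy-2-(3,4,5-trihydroxyphenyl)chroman-3-yl 4-hydroxy-3,5-dimethoxybenzoate
Conditions: H2 (1 atm), Pd(OH)2/C, THF/MeOH, rt, then filtration under argon
Reagents that add atoms: none
Why: Catalytic hydrogenolysis should cleave all six O-benzyl ethers (five on the flavan, one on the syringoyl unit) under neutral conditions that spare the ester, the two methyl ethers and the cyclic C2–O1 ether, and it touches no stereocentre.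

Compound list
1 | 3,4,5-tris(benzyloxy)benzaldehyde | O=Cc1cc(OCc2ccccc2)c(OCc2ccccc2)c(OCc2ccccc2)c1 | starting material
2 | vinylmagnesium bromide | C=C[Mg]Br | starting material
3 | racemic 1-[3,4,5-tris(benzyloxy)phenyl]prop-2-en-1-ol | C=CC(O)c1cc(OCc2ccccc2)c(OCc2ccccc2)c(OCc2ccccc2)c1 | intermediate
4 | (S)-[(R)-oxiran-2-yl][3,4,5-tris(benzyloxy)phenyl]methanol (erythro) | O1C[C@@H]1[C@@H](O)c1cc(OCc2ccccc2)c(OCc2ccccc2)c(OCc2ccccc2)c1 | intermediate
5 | 3,5-bis(benzyloxy)phenol | Oc1cc(OCc2ccccc2)cc(OCc2ccccc2)c1 | starting material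
6 | (R)-2-{(R)-[3,5-bis(benzyloxy)phenoxy][3,4,5-tris(benzyloxy)phenyl]methyl}oxirane (threo) | O1C[C@@H]1[C@@H](c1cc(OCc2ccccc2)c(OCc2ccccc2)c(OCc2ccccc2)c1)Oc1cc(OCc2ccccc2)cc(OCc2ccccc2)c1 | intermediate
7 | (2R,3R)-5,7-bis(benzyloxy)-2-[3,4,5-tris(benzyloxy)phenyl]chroman-3-ol | O[C@@H]1Cc2c(OCc3ccccc3)cc(OCc3ccccc3)cc2O[C@@H]1c1cc(OCc2ccccc2)c(OCc2ccccc2)c(OCc2ccccc2)c1 | intermediate
8 | 4-(benzyloxy)-3,5-dimethoxybenzoic acid | COc1cc(C(=O)O)cc(OC)c1OCc1ccccc1 | starting material
9 | (2R,3R)-5,7-bis(benzyloxy)-2-[3,4,5-tris(benzyloxy)phenyl]chroman-3-yl 4-(benzyloxy)-3,5-dimethoxybenzoate | COc1cc(C(=O)O[C@@H]2Cc3c(OCc4ccccc4)cc(OCc4ccccc4)cc3O[C@@H]2c2cc(OCc3ccccc3)c(OCc3ccccc3)c(OCc3ccccc3)c2)cc(OC)c1OCc1ccccc1 | intermediate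
10 | epigallocatechin 3-O-(3,5-di-O-methylgallate) | COc1cc(C(=O)O[C@@H]2Cc3c(O)cc(O)cc3O[C@@H]2c2cc(O)c(O)c(O)c2)cc(OC)c1O | target

Total step count: 6. Longest linear sequence: 6 steps (1 → 3 → 4 → 6 → 7 → 9 → 10).

Steps most likely to fail

Step 4. The Lewis acid may ionise the doubly activated benzylic C2–O bond, which would epimerise C2 or expel the phenol. The activated epoxide may also rearrange by hydride shift before the arene attacks. The fallback forms the same C4–C4a bond by an anionic Parham cycloalkylation and sets out from 4 and 5. Ortho-selective bromination of 5 (NBS, cat. i-Pr2NH, CH2Cl2, −78 °C to 0 °C) should give 2-bromo-3,5-bis(benzyloxy)phenol F1. Mitsunobu coupling of F1 with 4 (PPh3, DIAD, toluene) should give, with inversion, (R)-2-{(R)-[3,5-bis(benzyloxy)-2-bromophenoxy][3,4,5-tris(benzyloxy)phenyl]methyl}oxirane F2. MgBr2·OEt2 in THF opens the oxirane at its terminal carbon to (1R,2S)-1-[3,5-bis(benzyloxy)-2-bromophenoxy]-3-bromo-1-[3,4,5-tris(benzyloxy)phenyl]propan-2-ol F3, held in the flask as its magnesium alkoxide. n-BuLi at −78 °C then performs bromine–lithium exchange on the aryl bromide, and the aryllithium displaces the primary bromide (6-exo-tet). After aqueous work-up the route is rejoined at 7.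

Step 3. Displacement by the bulky, ambident phloroglucinol-type phenoxide may be slow. The alkoxyphosphonium ion could then ionise, eroding configuration at the benzylic carbon, or be captured through a ring carbon of the phenoxide. The fallback does the inversion with a carboxylate and makes the aryl–oxygen bond at the arene carbon, where the stereocentre is not touched. It sets out from 4. Mitsunobu inversion with 4-nitrobenzoic acid (PPh3, DIAD, THF, 0 °C) should give (R)-[(R)-oxiran-2-yl][3,4,5-tris(benzyloxy)phenyl]methyl 4-nitrobenzoate F4. Brief methanolysis (K2CO3, MeOH, 0 °C) should give the threo alcohol (R)-[(R)-oxiran-2-yl][3,4,5-tris(benzyloxy)phenyl]methanol F5. Chan–Lam O-arylation of F5 with 3,5-bis(benzyloxy)phenylboronic acid (Cu(OAc)2, DMAP, 4 Å MS, CH2Cl2, O2, rt) proceeds with retention and rejoins the route at 6.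

Step 2. The rate difference between the enantiomers of this slowly epoxidised terminal vinyl carbinol may be too small. Epoxy alcohol collected near half conversion would then carry material from the slow enantiomer, and long contact with titanium could open the product. The fallback hands enantiomer separation to an enzyme and runs the epoxidation as a matched reaction to full conversion. It sets out from 3. Acylation with vinyl acetate catalysed by a lipase (immobilised Candida antarctica lipase B, MTBE, rt) should acetylate the (R)-enantiomer selectively to (R)-1-[3,4,5-tris(benzyloxy)phenyl]prop-2-en-1-yl acetate F6, which is separated from the unreacted (S)-alcohol. Methanolysis (K2CO3, MeOH) gives (R)-1-[3,4,5-tris(benzyloxy)phenyl]prop-2-en-1-ol F7. Epoxidation of F7 with Ti(OiPr)4, L-(+)-DIPT and t-BuOOH (1.1 equiv), where reagent and substrate preferences reinforce each other, rejoins the route at 4.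

Further compounds
F1 | step 4 | 2-bromo-3,5-bis(benzyloxy)phenol | Oc1cc(OCc2ccccc2)cc(OCc2ccccc2)c1Br
F2 | step 4 | (R)-2-{(R)-[3,5-bis(benzyloxy)-2-bromophenoxy][3,4,5-tris(benzyloxy)phenyl]methyl}oxirane | O1C[C@@H]1[C@@H](c1cc(OCc2ccccc2)c(OCc2ccccc2)c(OCc2ccccc2)c1)Oc1cc(OCc2ccccc2)cc(OCc2ccccc2)c1Br
F3 | step 4 | (1R,2S)-1-[3,5-bis(benzyloxy)-2-bromophenoxy]-3-bromo-1-[3,4,5-tris(benzyloxy)phenyl]propan-2-ol | BrC[C@@H](O)[C@@H](c1cc(OCc2ccccc2)c(OCc2ccccc2)c(OCc2ccccc2)c1)Oc1cc(OCc2ccccc2)cc(OCc2ccccc2)c1Br
F4 | step 3 | (R)-[(R)-oxiran-2-yl][3,4,5-tris(benzyloxy)phenyl]methyl 4-nitrobenzoate | O1C[C@@H]1[C@H](OC(=O)c1ccc(cc1)[N+](=O)[O-])c1cc(OCc2ccccc2)c(OCc2ccccc2)c(OCc2ccccc2)c1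
F5 | step 3 | (R)-[(R)-oxiran-2-yl][3,4,5-tris(benzyloxy)phenyl]methanol (threo) | O1C[C@@H]1[C@H](O)c1cc(OCc2ccccc2)c(OCc2ccccc2)c(OCc2ccccc2)c1
F6 | step 2 | (R)-1-[3,4,5-tris(benzyloxy)phenyl]prop-2-en-1-yl acetate | C=C[C@@H](OC(C)=O)c1cc(OCc2ccccc2)c(OCc2ccccc2)c(OCc2ccccc2)c1
F7 | step 2 | (R)-1-[3,4,5-tris(benzyloxy)phenyl]prop-2-en-1-ol | C=C[C@@H](O)c1cc(OCc2ccccc2)c(OCc2ccccc2)c(OCc2ccccc2)c1
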